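**Retrosynthetic overview**
1. Glaucolide L ⇐ O13‑desilylation and peripheral peracid epoxidation of the E‑4,5‑alkene of a macrocyclic 7(11)‑en‑12,6‑olide (the epoxide is the last ring formed).
2. That macrocycle ⇐ a 2‑silyl‑3,4‑disubstituted furan in one operation: singlet‑oxygen dearomatisation to a Z‑4‑oxo‑enoate silyl ester, Nozaki–Hiyama–Kishi closure of C5–C6 (ten‑membered ring), then in situ lactonisation (butenolide).
3. The furan seco‑precursor ⇐ C7–C8 bond from a C4‑lithiated 2‑silyl‑3‑furanmethanol and a cis‑β‑methyl‑γ‑lactone; C8 is set by CBS reduction, followed by two acylations.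
4. The silylfuran ⇐ furan‑3‑ylmethanol (silylation, retro‑Brook); the lactone ⇐ pent‑4‑yn‑1‑ol (carboalumination–iodination, Z‑crotylboration for C1/C10, oxidative lactonisation).

Assumption: positions are referred to by germacrane numbering (ring C1–C10, lactone carbonyl C12, hydroxymethyl C13, C14 on C10, C15 on C4), and the listed reagents are taken as commercially available.

**Route**

Step 1
Reactants: 1 pent-4-yn-1-ol
Product: 3 (E)-5-iodo-4-methylpent-4-en-1-ol, via alkenyldimethylalane 2 (not isolated)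
Conditions: AlMe3 (3 equiv), Cp2ZrCl2 (0.25 equiv), CH2Cl2, 0 °C to rt; then I2, THF, −30 to 0 °C
Reagents that add atoms: trimethylaluminium (AlMe3) C[Al](C)C; iodine [I][I]
Why: Zirconium‑catalysed Negishi carboalumination adds methyl and aluminium syn across the terminal alkyne with methyl on the internal carbon, and iodinolysis with retention gives only the E alkenyl iodide (C4=C5 with C15).

Step 2
Reactants: 3 (E)-5-iodo-4-methylpent-4-en-1-ol
Product: 4 (E)-5-iodo-4-methylpent-4-enal
Conditions: PhI(OAc)2, TEMPO [(2,2,6,6-tetramethylpiperidin-1-yl)oxyl, 10 mol %], CH2Cl2, rt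
Reagents that add atoms: none
Why: Oxoammonium‑mediated (TEMPO/PhI(OAc)2) oxidation stops at the aldehyde and does not touch the alkenyl iodide.

Step 3
Reactants: 4 (E)-5-iodo-4-methylpent-4-enal; 5 cis-but-2-ene
Product: 10 (3S,4S,7E)-8-iodo-3,7-dimethylocta-1,7-dien-4-ol, via (Z)-crotylpotassium 6 (not isolated), via potassium crotylborate 7 (not isolated), via (Z)-crotyldiisopinocampheylborane 8 (not isolated), via borinate ester 9 (not isolated)
Conditions: 5, n-BuLi, KOt-Bu, THF, −78 to −45 °C; (+)-Ipc2BOMe [from (−)-α-pinene], −78 °C; BF3·OEt2, −78 °C; then 4, −78 °C; then NaOH, H2O2, 0 °C to rt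
Reagents that add atoms: none
Why: Brown asymmetric crotylboration proceeds through a closed chair transition state in which the Z‑crotyl geometry gives the syn C10‑methyl/C1‑hydroxyl relationship and the isopinocampheyl groups of the (−)-α-pinene series direct attack to the Re face of the aldehyde, setting C1 (S) and C10 (S).

Step 4
Reactants: 10 (3S,4S,7E)-8-iodo-3,7-dimethylocta-1,7-dien-4-ol
Product: 12 (3S,4S,7E)-8-iodo-3,7-dimethyloct-7-ene-1,4-diol, via B-alkyl-9-BBN adduct 11 (not isolated)
Conditions: 9-BBN (2.2 equiv), THF, 0 °C to rt; then NaOH, H2O2, 0 °C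
Reagents that add atoms: hydrogen peroxide OO
Why: Hydroboration–oxidation with bulky 9-BBN is anti‑Markovnikov and selective for the monosubstituted alkene over the trisubstituted iodo‑alkene, and no stereocentre is touched.

Step 5
Reactants: 12 (3S,4S,7E)-8-iodo-3,7-dimethyloct-7-ene-1,4-diol
Product: 13 (4S,5S)-5-[(3E)-4-iodo-3-methylbut-3-en-1-yl]-4-methyloxolan-2-one
Conditions: PhI(OAc)2 (2.5 equiv), TEMPO (20 mol %), CH2Cl2, rt
Reagents that add atoms: none
Why: TEMPO‑catalysed oxidative lactonisation oxidises the primary alcohol selectively and the resulting lactol on to the γ‑lactone, which protects O1 and turns C8 into an acylating carbon while the cis (4S,5S) relationship is carried over unchanged.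

Step 6
Reactants: 14 furan-3-ylmethanol
Product: 16 [2-(tert-butyldimethylsilyl)furan-3-yl]methanol, via silyl ether 15 (not isolated)
Conditions: n-BuLi (1.0 equiv), THF, −78 to 0 °C; TBSCl, 0 °C to rt; then n-BuLi (1.2 equiv), HMPA, −78 to 0 °C; aq NH4Cl
Reagents that add atoms: tert-butyldimethylsilyl chloride CC(C)(C)[Si](C)(C)Cl
Why: One‑pot O‑silylation, lithiation at C2 (the most acidic furan position, flanked by the ring oxygen and the CH2OSi group) and 1,4 O→C silyl migration (retro‑Brook rearrangement, driven by formation of the lithium alkoxide) places silicon on the carbon that becomes the lactone carbonyl C12.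

Step 7
Reactants: 16 [2-(tert-butyldimethylsilyl)furan-3-yl]methanol; 13 (4S,5S)-5-[(3E)-4-iodo-3-methylbut-3-en-1-yl]-4-methyloxolan-2-one
Product: 18 (3S,4S,7E)-1-[5-(tert-butyldimethylsilyl)-4-(hydroxymethyl)furan-3-yl]-4-hydroxy-8-iodo-3,7-dimethyloct-7-en-1-one, via dilithiofuran 17 (not isolated)
Conditions: 16 (1.3 equiv), n-BuLi (2.2 equiv per 16), DME, 0 °C, 15 min; then 13, THF, −78 °C; aq NH4Cl at −78 °C
Reagents that add atoms: none
Why: With C2 blocked by silicon the lithium alkoxide directs the second deprotonation to the adjacent C4 (directed ortho‑metalation), and the furyllithium adds once to the γ‑lactone because the tetrahedral lithium lactolate persists at −78 °C (lithium–iodine exchange with the alkenyl iodide is thermodynamically unfavourable for the chelated furyllithium), forming C7–C8 without creating a stereocentre.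

Step 8
Reactants: 18 (3S,4S,7E)-1-[5-(tert-butyldimethylsilyl)-4-(hydroxymethyl)furan-3-yl]-4-hydroxy-8-iodo-3,7-dimethyloct-7-en-1-one
Product: 20 (3S,4S,7E)-1-[5-(tert-butyldimethylsilyl)-4-{[(tert-butyldimethylsilyl)oxy]methyl}furan-3-yl]-8-iodo-3,7-dimethyl-1-oxooct-7-en-4-yl acetate, via mono-TBS ether 19 (not isolated)
Conditions: TBSCl (1.05 equiv), imidazole, CH2Cl2, 0 °C; then Ac2O, DMAP [4-(dimethylamino)pyridine], pyridine, rt
Reagents that add atoms: tert-butyldimethylsilyl chloride CC(C)(C)[Si](C)(C)Cl; acetic anhydride CC(=O)OC(C)=O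
Why: The silyl chloride discriminates the primary furylmethyl hydroxyl (O13) from the hindered secondary one, and DMAP‑catalysed acetylation in the same flask then caps O1, all without stereochemical change.

Step 9
Reactants: 20 (3S,4S,7E)-1-[5-(tert-butyldimethylsilyl)-4-{[(tert-butyldimethylsilyl)oxy]methyl}furan-3-yl]-8-iodo-3,7-dimethyl-1-oxooct-7-en-4-yl acetate
Product: 21 (1S,3S,4S,7E)-1-[5-(tert-butyldimethylsilyl)-4-{[(tert-butyldimethylsilyl)oxy]methyl}furan-3-yl]-1-hydroxy-8-iodo-3,7-dimethyloct-7-en-4-yl acetate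
Conditions: (R)-Me-CBS oxazaborolidine [(R)-1-methyl-3,3-diphenyltetrahydro-1H,3H-pyrrolo[1,2-c][1,3,2]oxazaborole, 0.2 equiv], BH3·SMe2, THF, −30 °C; aq NH4Cl
Reagents that add atoms: none
Why: Corey–Bakshi–Shibata reduction binds the ketone with the furyl group as the large substituent and delivers hydride to the Re face under reagent control, giving the C8 (S) carbinol while the acetate and the iodo‑alkene are inert at −30 °C.

Step 10
Reactants: 21 (1S,3S,4S,7E)-1-[5-(tert-butyldimethylsilyl)-4-{[(tert-butyldimethylsilyl)oxy]methyl}furan-3-yl]-1-hydroxy-8-iodo-3,7-dimethyloct-7-en-4-yl acetate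
Product: 22 (1S,3S,4S,7E)-4-acetoxy-1-[5-(tert-butyldimethylsilyl)-4-{[(tert-butyldimethylsilyl)oxy]methyl}furan-3-yl]-8-iodo-3,7-dimethyloct-7-en-1-yl 2-methylprop-2-enoate
Conditions: methacryloyl chloride, Et3N, DMAP (cat.), CH2Cl2, 0 °C
Reagents that add atoms: methacryloyl chloride C=C(C)C(Cl)=O
Why: DMAP‑catalysed O‑acylation of the secondary alcohol installs the C8 methacrylate with retention of configuration.

Step 11
Reactants: 22 (1S,3S,4S,7E)-4-acetoxy-1-[5-(tert-butyldimethylsilyl)-4-{[(tert-butyldimethylsilyl)oxy]methyl}furan-3-yl]-8-iodo-3,7-dimethyloct-7-en-1-yl 2-methylprop-2-enoate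
Product: 25 (1S,6R,8S,10S,4E)-1-acetoxy-13-[(tert-butyldimethylsilyl)oxy]-8-(methacryloyloxy)germacra-4,7(11)-dien-12,6-olide, via furan endoperoxide 23 (not isolated), via silyl ester enal 24 (not isolated)
Conditions: O2, hν (visible), 5,10,15,20-tetraphenylporphyrin (1 mol %), CH2Cl2, −78 °C, then 0 °C, evaporate under Ar; then CrCl2 (10 equiv), NiCl2 (2 mol %), degassed DMSO/THF, rt, 0.002 M (slow addition)
Reagents that add atoms: dioxygen O=O
Why: Proposed new method: the electron‑rich silylfuran undergoes [4+2] cycloaddition with singlet oxygen much faster than the iodo‑alkene or the methacrylate can react, endoperoxide 23 collapses by the known 1,2‑silyl shift from C12 to the peroxide oxygen to the Z‑4‑oxo‑enoate silyl ester 24 (aromaticity is lost and C12 becomes the carboxyl carbon with full regiocontrol), and without isolation the alkenyl iodide is converted by nickel‑catalysed oxidative addition and transmetalation into an alkenylchromium (E geometry retained) that adds to the unmasked C6 aldehyde in a Nozaki–Hiyama–Kishi ten‑membered ring closure, after which the trivalent chromium alkoxide, held cis to the silyl ester, lactonises by 5‑exo acyl substitution with loss of silanolate; C6 is set in this ring closure and is expected, though not securely predicted, to come from the transition state with the aldehyde oxygen outside the forming E‑cycloalkene and the C8 acyloxy group pseudo‑equatorial, giving the 6,8‑cis (both α) product, which is 6R in 25 and becomes 6S after epoxidation; the closest known reaction types are the photooxygenation of 2‑silylfurans to γ‑hydroxybutenolides and Nozaki–Hiyama–Kishi macrocyclisations of alkenyl iodide aldehydes.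

Step 12
Reactants: 25 (1S,6R,8S,10S,4E)-1-acetoxy-13-[(tert-butyldimethylsilyl)oxy]-8-(methacryloyloxy)germacra-4,7(11)-dien-12,6-olide
Product: 26 (1S,4R,5R,6S,8S,10S)-1-acetoxy-13-[(tert-butyldimethylsilyl)oxy]-4,5-epoxy-8-(methacryloyloxy)germacr-7(11)-en-12,6-olide
Conditions: mCPBA, NaHCO3, CH2Cl2, 0 °C
Reagents that add atoms: 3-chloroperoxybenzoic acid OOC(=O)c1cccc(Cl)c1
Why: Prilezhaev epoxidation is chemoselective for the only electron‑rich alkene and stereospecific (E alkene gives the trans epoxide), and the peracid attacks the peripheral face of the E‑cycloalkene in the conformer that keeps H6 eclipsed with the C4 methyl (minimised allylic 1,3‑strain), that is the face syn to O6 and anti to C7, which gives the 4R,5R (4α,5β) epoxide.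

Step 13
Reactants: 26 (1S,4R,5R,6S,8S,10S)-1-acetoxy-13-[(tert-butyldimethylsilyl)oxy]-4,5-epoxy-8-(methacryloyloxy)germacr-7(11)-en-12,6-olide
Product: 27 glaucolide L
Conditions: HF·pyridine, pyridine, THF, 0 °C
Reagents that add atoms: none
Why: Pyridine‑buffered fluoride cleavage of the primary silyl ether leaves the epoxide, both esters and the butenolide intact and releases the C13 hydroxyl.

**Compound list**

1 | pent-4-yn-1-ol | C#CCCCO | starting material
2 | dimethyl[(1E)-5-(dimethylaluminiooxy)-2-methylpent-1-en-1-yl]aluminium | C[Al](C)OCCC/C(C)=C/[Al](C)C | intermediate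
3 | (E)-5-iodo-4-methylpent-4-en-1-ol | OCCC/C(C)=C/I | intermediate
4 | (E)-5-iodo-4-methylpent-4-enal | O=CCC/C(C)=C/I | intermediate
5 | cis-but-2-ene | C/C=C\C | starting material
6 | (Z)-but-2-en-1-ylpotassium | C/C=C\C[K] | intermediate
7 | potassium (Z)-but-2-en-1-yl(methoxy)bis[(1S,2R,3S,5S)-isopinocampheyl]borate | [K+].CO[B-](C/C=C\C)([C@H]1C[C@H]2C[C@@H]([C@@H]1C)C2(C)C)[C@H]1C[C@H]2C[C@@H]([C@@H]1C)C2(C)C | intermediate
8 | (Z)-but-2-en-1-ylbis[(1S,2R,3S,5S)-isopinocampheyl]borane | C/C=C\CB([C@H]1C[C@H]2C[C@@H]([C@@H]1C)C2(C)C)[C@H]1C[C@H]2C[C@@H]([C@@H]1C)C2(C)C | intermediate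
9 | diisopinocampheylborinate ester of 10 (O–B bond at C1 oxygen) | C=C[C@H](C)[C@@H](OB([C@H]1C[C@H]2C[C@@H]([C@@H]1C)C2(C)C)[C@H]1C[C@H]2C[C@@H]([C@@H]1C)C2(C)C)CC/C(C)=C/I | intermediate
10 | (3S,4S,7E)-8-iodo-3,7-dimethylocta-1,7-dien-4-ol | C=C[C@H](C)[C@@H](O)CC/C(C)=C/I | intermediate
11 | 9-[(3S,4S,7E)-4-hydroxy-8-iodo-3,7-dimethyloct-7-en-1-yl]-9-borabicyclo[3.3.1]nonane | B1(CC[C@H](C)[C@@H](O)CC/C(C)=C/I)C2CCCC1CCC2 | intermediate
12 | (3S,4S,7E)-8-iodo-3,7-dimethyloct-7-ene-1,4-diol | OCC[C@H](C)[C@@H](O)CC/C(C)=C/I | intermediate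
13 | (4S,5S)-5-[(3E)-4-iodo-3-methylbut-3-en-1-yl]-4-methyloxolan-2-one (cis lactone) | O=C1C[C@H](C)[C@@H](O1)CC/C(C)=C/I | intermediate
14 | furan-3-ylmethanol | OCc1ccoc1 | starting material
15 | tert-butyl(furan-3-ylmethoxy)dimethylsilane | CC(C)(C)[Si](C)(C)OCc1ccoc1 | intermediate
16 | [2-(tert-butyldimethylsilyl)furan-3-yl]methanol | OCc1ccoc1[Si](C)(C)C(C)(C)C | intermediate
17 | lithium [2-(tert-butyldimethylsilyl)-4-lithiofuran-3-yl]methanolate | [Li]OCc1c([Li])coc1[Si](C)(C)C(C)(C)C | intermediate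
18 | (3S,4S,7E)-1-[5-(tert-butyldimethylsilyl)-4-(hydroxymethyl)furan-3-yl]-4-hydroxy-8-iodo-3,7-dimethyloct-7-en-1-one | O=C(C[C@H](C)[C@@H](O)CC/C(C)=C/I)c1coc([Si](C)(C)C(C)(C)C)c1CO | intermediate
19 | (3S,4S,7E)-1-[5-(tert-butyldimethylsilyl)-4-{[(tert-butyldimethylsilyl)oxy]methyl}furan-3-yl]-4-hydroxy-8-iodo-3,7-dimethyloct-7-en-1-one | O=C(C[C@H](C)[C@@H](O)CC/C(C)=C/I)c1coc([Si](C)(C)C(C)(C)C)c1CO[Si](C)(C)C(C)(C)C | intermediate
20 | (3S,4S,7E)-1-[5-(tert-butyldimethylsilyl)-4-{[(tert-butyldimethylsilyl)oxy]methyl}furan-3-yl]-8-iodo-3,7-dimethyl-1-oxooct-7-en-4-yl acetate | O=C(C[C@H](C)[C@@H](OC(C)=O)CC/C(C)=C/I)c1coc([Si](C)(C)C(C)(C)C)c1CO[Si](C)(C)C(C)(C)C | intermediate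
21 | (1S,3S,4S,7E)-1-[5-(tert-butyldimethylsilyl)-4-{[(tert-butyldimethylsilyl)oxy]methyl}furan-3-yl]-1-hydroxy-8-iodo-3,7-dimethyloct-7-en-4-yl acetate | O[C@@H](C[C@H](C)[C@@H](OC(C)=O)CC/C(C)=C/I)c1coc([Si](C)(C)C(C)(C)C)c1CO[Si](C)(C)C(C)(C)C | intermediate
22 | (1S,3S,4S,7E)-4-acetoxy-1-[5-(tert-butyldimethylsilyl)-4-{[(tert-butyldimethylsilyl)oxy]methyl}furan-3-yl]-8-iodo-3,7-dimethyloct-7-en-1-yl 2-methylprop-2-enoate | C=C(C)C(=O)O[C@@H](C[C@H](C)[C@@H](OC(C)=O)CC/C(C)=C/I)c1coc([Si](C)(C)C(C)(C)C)c1CO[Si](C)(C)C(C)(C)C | intermediate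
23 | 2,5-endoperoxide of 22 (2,3,7-trioxabicyclo[2.2.1]hept-5-ene; silyl on bridgehead C12, H on bridgehead C6; bridgehead configuration undefined) | C=C(C)C(=O)O[C@@H](C[C@H](C)[C@@H](OC(C)=O)CC/C(C)=C/I)C1=C(CO[Si](C)(C)C(C)(C)C)C2([Si](C)(C)C(C)(C)C)OOC1O2 | intermediate
24 | tert-butyldimethylsilyl (2Z)-4-oxobut-2-enoate bearing CH2OTBS on C2 (C11) and the (1S,3S,4S,7E) side chain on C3 (C7); C6 aldehyde cis to the C12 silyl ester | C=C(C)C(=O)O[C@@H](C[C@H](C)[C@@H](OC(C)=O)CC/C(C)=C/I)/C(C=O)=C(/C(=O)O[Si](C)(C)C(C)(C)C)CO[Si](C)(C)C(C)(C)C | intermediate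
25 | (1S,6R,8S,10S,4E)-1-acetoxy-13-[(tert-butyldimethylsilyl)oxy]-8-(methacryloyloxy)germacra-4,7(11)-dien-12,6-olide | C=C(C)C(=O)O[C@H]1C[C@H](C)[C@@H](OC(C)=O)CC/C(C)=C/[C@H]2OC(=O)C(CO[Si](C)(C)C(C)(C)C)=C12 | intermediate
26 | (1S,4R,5R,6S,8S,10S)-1-acetoxy-13-[(tert-butyldimethylsilyl)oxy]-4,5-epoxy-8-(methacryloyloxy)germacr-7(11)-en-12,6-olide | C=C(C)C(=O)O[C@H]1C[C@H](C)[C@@H](OC(C)=O)CC[C@@]2(C)O[C@@H]2[C@H]2OC(=O)C(CO[Si](C)(C)C(C)(C)C)=C12 | intermediate
27 | glaucolide L, (1S,4R,5R,6S,8S,10S)-1-acetoxy-4,5-epoxy-13-hydroxy-8-(methacryloyloxy)germacr-7(11)-en-12,6-olide | C=C(C)C(=O)O[C@H]1C[C@H](C)[C@@H](OC(C)=O)CC[C@@]2(C)O[C@@H]2[C@H]2OC(=O)C(CO)=C12 | target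

**Step count and risk**

Total steps: 13. Longest linear sequence: 12 (steps 1–5 and 7–13); the furan branch is step 6.

Most likely to fail, in order:

Step 11. The telescoped dearomatisation and ring closure can fail in four ways: the silyl shift may be slow for the bulky silyl group, divalent chromium may reduce the ene‑dicarbonyl of 24, the alkoxide may attack silicon instead of the ester carbonyl, or C6 may form with the wrong configuration. The fallback sets out from 22 and closes the ring before the furan is dearomatised. Iridium‑catalysed C–H borylation ([Ir(OMe)(cod)]2, 4,4′-di-tert-butyl-2,2′-bipyridine, B2pin2) of the single remaining furan C–H gives the furyl pinacol boronate F1. Intramolecular Suzuki–Miyaura coupling with the alkenyl iodide (Pd(PPh3)4, Cs2CO3, THF/H2O, high dilution) gives the macrocyclic 2-alkenylfuran F2. Photooxygenation of F2 with hydrolytic work‑up gives the γ-hydroxybutenolide F3, a C6 hemiketal. NaBH4/CeCl3 reduction of its ring‑opened keto acid and acid‑induced relactonisation return the route at 25; C6 is then set by external hydride delivery and no chromium is involved.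

Step 7. The lithiation may not be clean at C4, or the furyllithium may undergo lithium–iodine exchange, enolise the lactone or add twice. The fallback sets out from 13 and joins the fragments at the aldehyde oxidation level with a non‑basic organocerium. i-Bu2AlH reduction at −78 °C gives the lactol F4. Dilithiofuran 17, transmetalated with CeCl3, adds to the open hydroxy‑aldehyde form of F4 to give the triol F5 (C8 epimers, of no consequence). TBSCl/imidazole silylates the primary hydroxyl to give the silyl ether diol F6. MnO2 oxidises only the furylic C8 carbinol, which returns the route at 19 (isolated in this variant and then acetylated as in the second half of step 8).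

Step 12. The peracid may attack the other face of the macrocyclic alkene. The fallback sets out from 25 and delivers the oxygen by double inversion instead of direct transfer. NBS in aqueous THF places bromine on the peripheral face at C5 and water on the tertiary C4 from the opposite face, giving the bromohydrin F7. Ag2O in CH2Cl2 closes F7 with inversion at C5 and returns the route at 26, with the epoxide on the face opposite to the one the electrophile attacks.

**Further compounds**
F1 | step 11 | pinacol boronate of 22 at the free furan carbon (C6) | C=C(C)C(=O)O[C@@H](C[C@H](C)[C@@H](OC(C)=O)CC/C(C)=C/I)c1c(B2OC(C)(C)C(C)(C)O2)oc([Si](C)(C)C(C)(C)C)c1CO[Si](C)(C)C(C)(C)C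
F2 | step 11 | macrocyclic 2-alkenylfuran, (1S,8S,10S,4E) ten-membered ring fused at furan C2/C3 (C6/C7), silyl on C12, CH2OTBS on C11 | C=C(C)C(=O)O[C@H]1C[C@H](C)[C@@H](OC(C)=O)CC/C(C)=C/c2oc([Si](C)(C)C(C)(C)C)c(CO[Si](C)(C)C(C)(C)C)c12
F3 | step 11 | 6-hydroxy analogue of 25 (γ-hydroxybutenolide, C6 hemiketal, configuration at C6 undefined) | C=C(C)C(=O)O[C@H]1C[C@H](C)[C@@H](OC(C)=O)CC/C(C)=C/C2(O)OC(=O)C(CO[Si](C)(C)C(C)(C)C)=C12
F4 | step 7 | (4S,5S)-5-[(3E)-4-iodo-3-methylbut-3-en-1-yl]-4-methyloxolan-2-ol (lactol, anomers) | OC1C[C@H](C)[C@@H](O1)CC/C(C)=C/I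
F5 | step 7 | (3S,4S,7E)-1-[5-(tert-butyldimethylsilyl)-4-(hydroxymethyl)furan-3-yl]-8-iodo-3,7-dimethyloct-7-ene-1,4-diol (C1 epimers) | OC(C[C@H](C)[C@@H](O)CC/C(C)=C/I)c1coc([Si](C)(C)C(C)(C)C)c1CO
F6 | step 7 | (3S,4S,7E)-1-[5-(tert-butyldimethylsilyl)-4-{[(tert-butyldimethylsilyl)oxy]methyl}furan-3-yl]-8-iodo-3,7-dimethyloct-7-ene-1,4-diol (C1 epimers) | OC(C[C@H](C)[C@@H](O)CC/C(C)=C/I)c1coc([Si](C)(C)C(C)(C)C)c1CO[Si](C)(C)C(C)(C)C
F7 | step 12 | 5-bromo-4-hydroxy-4,5-dihydro derivative of 25 (bromohydrin; C4 hydroxyl configured as the epoxide oxygen of 26, C5 bromine on the opposite face) | C=C(C)C(=O)O[C@H]1C[C@H](C)[C@@H](OC(C)=O)CC[C@@](C)(O)[C@@H](Br)[C@H]2OC(=O)C(CO[Si](C)(C)C(C)(C)C)=C12
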